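**Retrosynthetic overview**

1. The target is epicatechin-(4β→8)-epicatechin-(4β→6)-catechin; it is released by one global hydrogenolysis of a tridecabenzyl monobromo trimer 23.
2. Key disconnection: at C4 of the top unit both the C4–C4a bond (pyran ring) and the C4–C8 interflavan bond are cut, leading back to the acyclic aldehyde 21 (C4 = CHO) and the lower dimer 7. One Lewis acid operation closes the top pyran ring and forges the interflavan bond.
3. Enabling feature: ring A of the top unit is a phloroglucinol ring. C4a lies ortho to O1 and to C5–O and para to C7–O, so it attacks a C4 aldehyde to close O1–C2–C3–C4–C4a–C8a and then stabilises the C4 cation. The 3,5-dioxygenated phenoxy group is twofold symmetric, so only one ring can form.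
4. Aldehyde 21: C2 and C3 come from an Evans syn-glycolate aldol with 3,4-bis(benzyloxy)benzaldehyde; the O1–aryl bond comes from O-arylation of the benzylic hydroxyl (no bond to the stereocentre is broken, so syn aldol gives 2,3-cis).
5. Dimer 7: a 4β-alkoxy electrophile from (−)-epicatechin plus 8-bromo catechin nucleophile (4β→6). Ring order: the middle and bottom pyran rings are bought with the flavanols; the top pyran ring is the only ring made and is closed last.

Key step: step 13

Assumption: 1,3-bis(benzyloxy)-5-iodobenzene (18) is taken as a catalogue compound; otherwise it follows in one benzylation from 5-iodoresorcinol.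

**Route**

Step 1
Reactants: 1 (+)-catechin
Product: 2 5,7,3',4'-tetra-O-benzyl-(+)-catechin, (2R,3S), C3 hydroxyl free
Conditions: BnBr, K2CO3, DMF, 0 °C to rt
Reagents that add atoms: benzyl bromide, BrCc1ccccc1
Why: Williamson etherification in which K2CO3 deprotonates only the four phenols, so the C3 alcohol stays free and no stereocentre is touched.

Step 2
Reactants: 2 5,7,3',4'-tetra-O-benzyl-(+)-catechin
Product: 3 8-bromo-5,7,3',4'-tetra-O-benzyl-(+)-catechin
Conditions: NBS, CH2Cl2, −78 °C to rt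
Reagents that add atoms: N-bromosuccinimide, O=C1CCC(=O)N1Br
Why: Electrophilic aromatic bromination should go to C8, the most nucleophilic ring A position of 5,7-di-O-benzyl flavan-3-ols, and the bromine then serves as a removable block that leaves C6 as the only nucleophilic carbon.

Step 3
Reactants: 4 (−)-epicatechin
Product: 5 5,7,3',4'-tetra-O-benzyl-(−)-epicatechin, (2R,3R), C3 hydroxyl free
Conditions: BnBr, K2CO3, DMF, −10 °C to rt
Reagents that add atoms: benzyl bromide, BrCc1ccccc1
Why: Williamson etherification of the four phenols as in step 1, kept cold so that C2 of the 2,3-cis flavanol does not epimerise by base-induced ring opening.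

Step 4
Reactants: 5 5,7,3',4'-tetra-O-benzyl-(−)-epicatechin
Product: 6 4β-(2-ethoxyethoxy)-5,7,3',4'-tetra-O-benzyl-epicatechin, (2R,3R,4S), 3,4-trans
Conditions: DDQ, 2-ethoxyethanol, CH2Cl2, rt
Reagents that add atoms: 2-ethoxyethanol, CCOCCO
Why: DDQ benzylic oxidation (hydride abstraction at C4 gives a cation stabilised by ring A) followed by capture by the alcohol on the face opposite the C3 hydroxyl and C2 aryl group should give the 4β ether.

Step 5
Reactants: 6 4β-(2-ethoxyethoxy)-5,7,3',4'-tetra-O-benzyl-epicatechin; 3 8-bromo-5,7,3',4'-tetra-O-benzyl-(+)-catechin (3–4 equiv, excess recovered)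
Product: 7 5,7,3',4'-tetra-O-benzyl-epicatechin-(4β→6)-8-bromo-5,7,3',4'-tetra-O-benzylcatechin, both C3 hydroxyls free
Conditions: TMSOTf (cat.), CH2Cl2, −78 °C
Reagents that add atoms: none
Why: Lewis acid Friedel–Crafts interflavan coupling in which the C4 cation of 6 is attacked by C6 of 3 (its only free ring A carbon) on the face trans to the C3 hydroxyl, setting the 4β configuration, while the excess of 3 holds back self-condensation of 6.

Step 6
Reactants: 8 (S)-4-benzyl-1,3-oxazolidin-2-one; 9 (benzyloxy)acetyl chloride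
Product: 11 (S)-4-benzyl-3-[(benzyloxy)acetyl]-1,3-oxazolidin-2-one, via lithium oxazolidinide 10 (not isolated)
Conditions: n-BuLi, THF, −78 °C; then 9, −78 to 0 °C
Reagents that add atoms: none
Why: N-acylation of the lithiated Evans auxiliary by the acid chloride is a standard, clean imide synthesis.

Step 7
Reactants: 11 (S)-4-benzyl-3-[(benzyloxy)acetyl]-1,3-oxazolidin-2-one; 12 3,4-bis(benzyloxy)benzaldehyde
Product: 15 (4S)-4-benzyl-3-{(2S,3R)-2-(benzyloxy)-3-[3,4-bis(benzyloxy)phenyl]-3-hydroxypropanoyl}-1,3-oxazolidin-2-one, via boron enolate 13 (not isolated), via boron aldolate 14 (not isolated)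
Conditions: Bu2BOTf, Et3N, CH2Cl2, 0 °C; then 12, −78 to 0 °C; then pH 7 buffer, MeOH, H2O2
Reagents that add atoms: none
Why: Evans syn-glycolate aldol through the Z boron enolate and a Zimmerman–Traxler transition state, in which the (S)-benzyl auxiliary fixes both new centres as (2S,3R), the syn pair that becomes C3 and C2 of the top unit.

Step 8
Reactants: 15 Evans syn-aldol adduct
Product: 16 (1R,2R)-2-(benzyloxy)-1-[3,4-bis(benzyloxy)phenyl]propane-1,3-diol
Conditions: LiBH4, MeOH (1 equiv), THF, 0 °C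
Reagents that add atoms: none
Why: Reductive cleavage of the N-acyl oxazolidinone by LiBH4 gives the primary alcohol and returns the auxiliary without touching either stereocentre.

Step 9
Reactants: 16 (1R,2R)-2-(benzyloxy)-1-[3,4-bis(benzyloxy)phenyl]propane-1,3-diol
Product: 17 (1R,2R)-2-(benzyloxy)-1-[3,4-bis(benzyloxy)phenyl]-3-[(tert-butyldiphenylsilyl)oxy]propan-1-ol
Conditions: TBDPSCl, imidazole, CH2Cl2, 0 °C to rt
Reagents that add atoms: tert-butyl(chloro)diphenylsilane, CC(C)(C)[Si](Cl)(c1ccccc1)c1ccccc1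
Why: Selective silylation of the primary over the hindered benzylic secondary hydroxyl, with the bulky TBDPS group chosen because it should not migrate to the neighbouring alkoxide in step 10.

Step 10
Reactants: 17 mono-TBDPS ether; 18 1,3-bis(benzyloxy)-5-iodobenzene
Product: 19 {[(2R,3R)-2-(benzyloxy)-3-[3,4-bis(benzyloxy)phenyl]-3-[3,5-bis(benzyloxy)phenoxy]propyl]oxy}(tert-butyl)diphenylsilane
Conditions: CuI (10 mol %), 3,4,7,8-tetramethyl-1,10-phenanthroline (20 mol %), Cs2CO3, 4 Å MS, toluene, 110 °C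
Reagents that add atoms: none
Why: Ullmann-type copper-catalysed C–O coupling of a secondary alcohol with an aryl iodide forms the O1–aryl bond without breaking any bond at the benzylic stereocentre, so the syn relationship from the aldol is retained and becomes 2,3-cis.

Step 11
Reactants: 19 aryl ether TBDPS ether
Product: 20 (2R,3R)-2-(benzyloxy)-3-[3,4-bis(benzyloxy)phenyl]-3-[3,5-bis(benzyloxy)phenoxy]propan-1-ol
Conditions: TBAF, AcOH, THF, rt
Reagents that add atoms: none
Why: Fluoride desilylation buffered with acetic acid frees the primary alcohol without base-induced loss of the β-aryloxy group.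

Step 12
Reactants: 20 primary alcohol
Product: 21 (2S,3R)-2-(benzyloxy)-3-[3,4-bis(benzyloxy)phenyl]-3-[3,5-bis(benzyloxy)phenoxy]propanal
Conditions: DMP, NaHCO3, CH2Cl2, 0 °C to rt; used crude
Reagents that add atoms: none
Why: Dess–Martin oxidation under buffered, base-free conditions should give the α-alkoxy aldehyde without epimerisation at C2 or β-elimination of the aryloxy group.

Step 13
Reactants: 21 (2S,3R)-2-(benzyloxy)-3-[3,4-bis(benzyloxy)phenyl]-3-[3,5-bis(benzyloxy)phenoxy]propanal; 7 lower dimer (1.5 equiv, excess recovered)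
Product: 23 3-O-benzyl-5,7,3',4'-tetra-O-benzyl-epicatechin-(4β→8)-5,7,3',4'-tetra-O-benzyl-epicatechin-(4β→6)-8-bromo-5,7,3',4'-tetra-O-benzylcatechin, via flavan-3,4-diol 3-O-benzyl ether 22 (not isolated)
Conditions: Sc(OTf)3 (20 mol %), 4 Å MS, CH2Cl2, −40 to 0 °C
Reagents that add atoms: none
Why: Proposed new method: Sc(OTf)3 activates the aldehyde of 21 and the ring A carbon ortho to the ether oxygen, which is also ortho and para to the two benzyloxy groups, attacks the carbonyl carbon in a 6-exo-trig Friedel–Crafts hydroxyalkylation that closes O1–C2–C3–C4–C4a–C8a to the flavan-3,4-diol ether 22; 22 ionises at once to the C4 benzylic cation, stabilised by the same three oxygens, and C8 of the upper unit of 7 captures it. The closest known reactions are the twofold Friedel–Crafts arylation of an aldehyde by electron-rich arenes and, for the second half, the Lewis acid coupling of 4-hydroxy- or 4-alkoxyflavan-3-ol derivatives with flavan-3-ol nucleophiles (as in step 5); new is their concatenation, in which the flavan-4-yl cation is born from an acyclic aldehyde in the presence of the nucleophile. C2 and C3 pass unchanged from the aldol, the transient C4 carbinol centre of 22 is erased on ionisation, and the final C4 centre is set in the capture: the arene adds to the face opposite the cis C2 aryl and C3 benzyloxy groups, giving the 3,4-trans (4β) bond as in the known couplings of 2,3-cis flavan-4-yl cations. Should 7 add to the aldehyde first, the diarylcarbinol formed ionises to a cation stabilised by ring A of 7 and the tethered ring A closes the same ring, so both orders of events converge on 23. The selectivities needed are closure by ring A and not ring B (trioxygenated against dioxygenated arene, six- against five-membered ring), attack through C8 and not C6 of the upper unit of 7 (the usual site of chain extension; C8 of the lower unit carries bromine and its C6 is substituted) and capture by 7 in preference to ring A of a second molecule (7 in excess). The twofold symmetry of the 3,5-bis(benzyloxy)phenoxy group makes both ortho carbons give the same ring.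

Step 14
Reactants: 23 tridecabenzyl monobromo trimer
Product: 24 arecatannin B1, epicatechin-(4β→8)-epicatechin-(4β→6)-catechin
Conditions: H2 (1 atm), Pd(OH)2/C, Et3N, THF/MeOH/H2O, rt
Reagents that add atoms: none
Why: Catalytic hydrogenolysis should remove all thirteen benzyl ethers and the aryl bromide in one operation, with Et3N trapping HBr so that the acid-labile interflavan bonds and all eight stereocentres stay intact.

**Compound list**

1 | (+)-catechin, (2R,3S) | O[C@H]1Cc2c(O)cc(O)cc2O[C@@H]1c1ccc(O)c(O)c1 | starting material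
2 | 5,7,3',4'-tetra-O-benzyl-(+)-catechin | O[C@H]1Cc2c(OCc4ccccc4)cc(OCc4ccccc4)cc2O[C@@H]1c3ccc(OCc4ccccc4)c(OCc4ccccc4)c3 | intermediate
3 | 8-bromo-5,7,3',4'-tetra-O-benzyl-(+)-catechin | O[C@H]1Cc2c(OCc4ccccc4)cc(OCc4ccccc4)c(Br)c2O[C@@H]1c3ccc(OCc4ccccc4)c(OCc4ccccc4)c3 | intermediate
4 | (−)-epicatechin, (2R,3R) | O[C@@H]1Cc2c(O)cc(O)cc2O[C@@H]1c1ccc(O)c(O)c1 | starting material
5 | 5,7,3',4'-tetra-O-benzyl-(−)-epicatechin | O[C@@H]1Cc2c(OCc4ccccc4)cc(OCc4ccccc4)cc2O[C@@H]1c3ccc(OCc4ccccc4)c(OCc4ccccc4)c3 | intermediate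
6 | 4β-(2-ethoxyethoxy)-5,7,3',4'-tetra-O-benzyl-epicatechin, (2R,3R,4S) | O[C@@H]1[C@@H](OCCOCC)c2c(OCc4ccccc4)cc(OCc4ccccc4)cc2O[C@@H]1c3ccc(OCc4ccccc4)c(OCc4ccccc4)c3 | intermediate
7 | 5,7,3',4'-tetra-O-benzyl-epicatechin-(4β→6)-8-bromo-5,7,3',4'-tetra-O-benzylcatechin | c1c(OCc4ccccc4)cc(OCc4ccccc4)c2c1O[C@H](c3ccc(OCc4ccccc4)c(OCc4ccccc4)c3)[C@H](O)[C@H]2c1c(OCc4ccccc4)c(Br)c2c(c1OCc4ccccc4)C[C@H](O)[C@@H](c3ccc(OCc4ccccc4)c(OCc4ccccc4)c3)O2 | intermediate
8 | (S)-4-benzyl-1,3-oxazolidin-2-one | O=C1OC[C@H](Cc2ccccc2)N1 | starting material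
9 | (benzyloxy)acetyl chloride | O=C(Cl)COCc1ccccc1 | starting material
10 | lithium (S)-4-benzyl-2-oxo-1,3-oxazolidin-3-ide | [Li+].O=C1OC[C@H](Cc2ccccc2)[N-]1 | intermediate (not isolated)
11 | (S)-4-benzyl-3-[(benzyloxy)acetyl]-1,3-oxazolidin-2-one | O=C1OC[C@H](Cc2ccccc2)N1C(=O)COCc1ccccc1 | intermediate
12 | 3,4-bis(benzyloxy)benzaldehyde | O=Cc1ccc(OCc2ccccc2)c(OCc2ccccc2)c1 | starting material
13 | (Z)-dibutylboron enolate of 11 | CCCCB(CCCC)O/C(=C\OCc1ccccc1)N1C(=O)OC[C@@H]1Cc1ccccc1 | intermediate (not isolated)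
14 | dibutylboron aldolate of 15 | CCCCB(CCCC)O[C@H](c3ccc(OCc4ccccc4)c(OCc4ccccc4)c3)[C@H](OCc4ccccc4)C(=O)N1C(=O)OC[C@@H]1Cc1ccccc1 | intermediate (not isolated)
15 | (4S)-4-benzyl-3-{(2S,3R)-2-(benzyloxy)-3-[3,4-bis(benzyloxy)phenyl]-3-hydroxypropanoyl}-1,3-oxazolidin-2-one | O[C@H](c3ccc(OCc4ccccc4)c(OCc4ccccc4)c3)[C@H](OCc4ccccc4)C(=O)N1C(=O)OC[C@@H]1Cc1ccccc1 | intermediate
16 | (1R,2R)-2-(benzyloxy)-1-[3,4-bis(benzyloxy)phenyl]propane-1,3-diol | O[C@H](c3ccc(OCc4ccccc4)c(OCc4ccccc4)c3)[C@H](OCc4ccccc4)CO | intermediate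
17 | (1R,2R)-2-(benzyloxy)-1-[3,4-bis(benzyloxy)phenyl]-3-[(tert-butyldiphenylsilyl)oxy]propan-1-ol | O[C@H](c3ccc(OCc4ccccc4)c(OCc4ccccc4)c3)[C@H](OCc4ccccc4)CO[Si](c1ccccc1)(c1ccccc1)C(C)(C)C | intermediate
18 | 1,3-bis(benzyloxy)-5-iodobenzene | Ic1cc(OCc2ccccc2)cc(OCc2ccccc2)c1 | starting material
19 | {[(2R,3R)-2-(benzyloxy)-3-[3,4-bis(benzyloxy)phenyl]-3-[3,5-bis(benzyloxy)phenoxy]propyl]oxy}(tert-butyl)diphenylsilane | c4ccccc4COc1cc(OCc4ccccc4)cc(c1)O[C@H](c3ccc(OCc4ccccc4)c(OCc4ccccc4)c3)[C@H](OCc4ccccc4)CO[Si](c1ccccc1)(c1ccccc1)C(C)(C)C | intermediate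
20 | (2R,3R)-2-(benzyloxy)-3-[3,4-bis(benzyloxy)phenyl]-3-[3,5-bis(benzyloxy)phenoxy]propan-1-ol | c4ccccc4COc1cc(OCc4ccccc4)cc(c1)O[C@H](c3ccc(OCc4ccccc4)c(OCc4ccccc4)c3)[C@H](OCc4ccccc4)CO | intermediate
21 | (2S,3R)-2-(benzyloxy)-3-[3,4-bis(benzyloxy)phenyl]-3-[3,5-bis(benzyloxy)phenoxy]propanal | c4ccccc4COc1cc(OCc4ccccc4)cc(c1)O[C@H](c3ccc(OCc4ccccc4)c(OCc4ccccc4)c3)[C@H](OCc4ccccc4)C=O | intermediate
22 | (2R,3R)-3,5,7-tris(benzyloxy)-2-[3,4-bis(benzyloxy)phenyl]chroman-4-ol, both C4 epimers (2,3-cis flavan-3,4-diol 3-O-benzyl ether) | c4ccccc4COc1cc(OCc4ccccc4)c2c(c1)O[C@H](c3ccc(OCc4ccccc4)c(OCc4ccccc4)c3)[C@H](OCc4ccccc4)C2O | intermediate (not isolated)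
23 | 3-O-benzyl-5,7,3',4'-tetra-O-benzyl-epicatechin-(4β→8)-5,7,3',4'-tetra-O-benzyl-epicatechin-(4β→6)-8-bromo-5,7,3',4'-tetra-O-benzylcatechin | c4ccccc4COc1cc(OCc4ccccc4)c2c(c1)O[C@H](c3ccc(OCc4ccccc4)c(OCc4ccccc4)c3)[C@H](OCc4ccccc4)[C@H]2c1c(OCc4ccccc4)cc(OCc4ccccc4)c2c1O[C@H](c3ccc(OCc4ccccc4)c(OCc4ccccc4)c3)[C@H](O)[C@H]2c1c(OCc4ccccc4)c(Br)c2c(c1OCc4ccccc4)C[C@H](O)[C@@H](c3ccc(OCc4ccccc4)c(OCc4ccccc4)c3)O2 | intermediate
24 | arecatannin B1, epicatechin-(4β→8)-epicatechin-(4β→6)-catechin | Oc1cc(O)c2c(c1)O[C@H](c1ccc(O)c(O)c1)[C@H](O)[C@H]2c1c(O)cc(O)c2c1O[C@H](c1ccc(O)c(O)c1)[C@H](O)[C@H]2c1c(O)cc2c(c1O)C[C@H](O)[C@@H](c1ccc(O)c(O)c1)O2 | target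

**Step count and risks**

Total step count: 14. Longest linear sequence: 9 steps (steps 6 to 14, from 8 and 9 to 24).

Steps most likely to fail:

1. Step 13 (Proposed new method). The cation may be trapped by ring A of a second molecule of 21 or 23 (self-condensation), or the aldehyde may be arylated by 7 in ways that outrun ring closure, giving oligomeric mixtures. The fallback uses known chemistry and runs the ring closure and the interflavan coupling as two separate, individually precedented operations. It sets out from 21: acid-catalysed intramolecular Friedel–Crafts cyclisation (camphorsulfonic acid cat., CH2Cl2/2-ethoxyethanol, 0 °C), in which the alcohol in large excess intercepts the C4 cation, should give the isolable 3-O-benzyl-5,7,3',4'-tetra-O-benzyl-4β-(2-ethoxyethoxy)epicatechin F1, an electrophile of the same type as 6. F1 is then coupled with 7 (TMSOTf cat., CH2Cl2, −78 °C) exactly as in step 5 and the route is rejoined at 23. The top pyran ring is still the last ring formed.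

2. Step 10. Turnover of the hindered secondary alkoxide at copper may be slow, leaving time for silyl migration or oxidation of the benzylic alcohol at 110 °C. The fallback is a metal-free O-arylation that sets out from 17 and 18: 18 is oxidised in the presence of 1,3,5-trimethoxybenzene (mCPBA, TsOH·H2O, MeCN, rt) to [3,5-bis(benzyloxy)phenyl](2,4,6-trimethoxyphenyl)iodonium tosylate F2. The sodium alkoxide of 17 (NaH, toluene, rt) is then arylated by F2 through ligand coupling at trivalent iodine, the electron-rich trimethoxyphenyl group staying on iodine; no bond to the stereocentre is broken, and the route is rejoined at 19.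

3. Step 5. Self-condensation of 6 through its own free C8 may outpace attack by the bromine-deactivated C6 of 3. The fallback delivers the nucleophile intramolecularly through a temporary diester tether and sets out from 3 and 6: 3 is opened onto glutaric anhydride (DMAP, pyridine) to give 8-bromo-5,7,3',4'-tetra-O-benzylcatechin 3-O-hemiglutarate F3. F3 is esterified with the C3 hydroxyl of 6 (EDC, DMAP, CH2Cl2) to give the mixed glutarate diester of 3 and 6 F4. TMSOTf at high dilution (CH2Cl2, −40 °C) then forms the 4β→6 bond inside the tether to give the macrocyclic glutarate-bridged dimer F5, and NaOMe in MeOH/THF removes the tether, rejoining the route at 7. The tether length (glutarate shown) would be tuned if needed.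

**Further compounds**

F1 | step 13 | (2R,3R,4S)-3,5,7-tris(benzyloxy)-2-[3,4-bis(benzyloxy)phenyl]-4-(2-ethoxyethoxy)chromane (3-O-benzyl-5,7,3',4'-tetra-O-benzyl-4β-(2-ethoxyethoxy)epicatechin) | c4ccccc4COc1cc(OCc4ccccc4)c2c(c1)O[C@H](c3ccc(OCc4ccccc4)c(OCc4ccccc4)c3)[C@H](OCc4ccccc4)[C@H]2OCCOCC
F2 | step 10 | [3,5-bis(benzyloxy)phenyl](2,4,6-trimethoxyphenyl)iodonium 4-methylbenzenesulfonate | COc1cc(OC)c([I+]c2cc(OCc3ccccc3)cc(OCc3ccccc3)c2)c(OC)c1.Cc1ccc(cc1)S(=O)(=O)[O-]
F3 | step 5 | 8-bromo-5,7,3',4'-tetra-O-benzylcatechin 3-O-hemiglutarate | OC(=O)CCCC(=O)O[C@H]1Cc2c(OCc4ccccc4)cc(OCc4ccccc4)c(Br)c2O[C@@H]1c3ccc(OCc4ccccc4)c(OCc4ccccc4)c3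
F4 | step 5 | mixed glutarate diester of 3 (at O3) and 6 (at O3) | O=C(CCCC(=O)O[C@H]1Cc2c(OCc4ccccc4)cc(OCc4ccccc4)c(Br)c2O[C@@H]1c3ccc(OCc4ccccc4)c(OCc4ccccc4)c3)O[C@@H]1[C@@H](OCCOCC)c2c(OCc4ccccc4)cc(OCc4ccccc4)cc2O[C@@H]1c3ccc(OCc4ccccc4)c(OCc4ccccc4)c3
F5 | step 5 | macrocyclic 3,3''-O-glutarate-bridged derivative of dimer 7 | c1c(OCc4ccccc4)cc(OCc4ccccc4)c2c1O[C@H](c3ccc(OCc4ccccc4)c(OCc4ccccc4)c3)[C@H](OC(=O)CCCC(=O)O5)[C@H]2c1c(OCc4ccccc4)c(Br)c2c(c1OCc4ccccc4)C[C@H]5[C@@H](c3ccc(OCc4ccccc4)c(OCc4ccccc4)c3)O2
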